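How much free base must you charge so that 95 % of the electrophile has reacted at 8.0 h?

    electrophile + nucleophile → acid set free + product (k1 = 78 M⁻¹ h⁻¹)
    nucleophile + acid set free ⇌ protonated nucleophile, settled at all times (K2 = 7300 M⁻¹)
    acid set free + free base ⇌ salt of the base, settled at all times (K3 = 3.3 × 10⁶ M⁻¹)
    nucleophile + product ⇌ idle adduct, settled at all times (K4 = 25 M⁻¹)
    acid set free → by-product carried off (k5 = 0.35 h⁻¹)
    nucleophile ⇌ dormant form (K6 = 0.23, k6 = 4.3 h⁻¹)

electrophile 0.050 M; nucleophile 0.0600 M; time 8.0 h

1. the concentration of free base at which the part of the electrophile that has reacted at 8.0 h is just 95 %, in M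

- what is said of product includes idle adduct
- the amount of free base is what is sought; it is there from the start
- run time (flask): 8.0 h

1. Count nucleophile. Each electrophile that reacts uses one nucleophile and sets free one acid, and that acid takes a second nucleophile unless free base binds it.

2. Free base binds acid more tightly than nucleophile does, 3.3 × 10⁶ M⁻¹ against 7300 M⁻¹, so charged base covers acid first.

3. As a first count, I take no acid as carried off and leave out dormant form and idle adduct.

4. Reaching 95 % demands 0.0950 M of nucleophile, and you charged 0.0600 M.

5. The gap, 0.0350 M, is the base bill: nucleophile demanded minus nucleophile charged.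

6. The forecast gives 0.0368 M: “the base must cover about 0.037 M of the 0.0475 M acid formed”.

7. The simulation gives 0.0360 M, close to the bill. In that flask the reaction of electrophile with nucleophile did half its turnover by 0.254 h, and by 0.800 h free base was down to 2.04 % of its charge. The electrophile used then rose from 86.1 % at 2.00 h to 91.5 % at 4.00 h, while the carry-off of acid reached half its turnover by 5.68 h. Charged with 0.0288 M of free base, the bill allows 88.8 % reacted, and that flask gave 91.1 %.

The rate constants were set for the occasion; no experiment stands behind them.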